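Labels: the cyclobutane is Ca–Cb–Cc–Cd. Ca and Cd carry the 2-aminoimidazoles, Cb and Cc carry the CH2NH–CO–pyrrole arms.
Cuts: (a) both imidazoles go back to Ca/Cd–C(=O)CH2NH2 and then to Ca/Cd–CO2Et; (b) the amide N–C(=O) and CH2–N bonds go back to CH2OBn; (c) the ring bonds Ca–Cb and Cd–Cc are cut last.
Enabling feature: Cb–Cc with its two CH2–heteroatom arms is the C1–C4 chain of a C2-symmetric threitol. Ca–Cd with its two carbonyl-derived substituents is the α,α'-carbon pair of a succinate. The four-membered ring is therefore the union of a vicinal bis-electrophile and a vicinal bis-carbanion.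
Forward order: the cyclobutane is made first (step 2, one flask), then the arms (O → N → pyrrole amide), and both aminoimidazole rings last and together.
Stereochemistry: Cb and Cc come from (S,S)-threitol through two SN2 inversions. Ca and Cd are enolisable and are driven by base to the all-trans thermodynamic minimum.
A third ester on Ca, removed in step 3, fixes where the second carbanion sits and so shuts off the competing three-membered ring.

Key step: step 2

Remark on the chemistry: the 4(5)-tautomers of the 2-aminoimidazoles interconvert, so the tautomer drawn for the target counts as the product of step 11. The target is taken as the free base.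

Step 1
Reactants: 1 (2S,3S)-1,4-di-O-benzylthreitol
Product: 3 (4S,5S)-4,5-bis(benzyloxymethyl)-1,3,2-dioxathiolane 2,2-dioxide, via cyclic sulfite 2 (not isolated)
Conditions: SOCl2, CH2Cl2, 40 °C; then MeCN–H2O, RuCl3 hydrate (cat.), NaIO4, 0 °C
Reagents that add atoms: thionyl chloride O=S(Cl)Cl; sodium periodate [Na+].[O-]I(=O)(=O)=O
Why: Sulfite formation followed by RuO4-catalysed S-oxidation is the standard cyclic sulfate synthesis from vicinal diols; no C–O bond is touched, so both S centres are kept, and the short cold oxidation should spare the benzyl ethers.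

Step 2
Reactants: 3 (4S,5S)-4,5-bis(benzyloxymethyl)-1,3,2-dioxathiolane 2,2-dioxide; 4 triethyl ethane-1,1,2-tricarboxylate
Product: 7 triethyl (2S,3R,4R)-3,4-bis(benzyloxymethyl)cyclobutane-1,1,2-tricarboxylate, via dilithio dianion 5 (not isolated), via ring-opened sulfate 6 (not isolated)
Conditions: 4 (1.05 equiv), LiN(iPr)2 (2.0 equiv), THF, −78 °C; 3 (1.0 equiv), −78 → 0 °C; then DMPU, 65 °C
Reagents that add atoms: none
Why: Proposed new method: dianion 5 should react first through its more basic ester-enolate carbon Cd, which opens 3 at Cc by SN2 with inversion to give 6, and on heating the remaining malonate carbanion Ca displaces the secondary sulfate monoester at Cb, again with inversion, in a 4-exo-tet closure of the cyclobutane (attack in the reverse order would end in the same product). The closest known reaction types are the double alkylation of succinate dianions with 1,n-dihalides to trans-cycloalkane-1,2-dicarboxylates, the cyclopropanation of malonates with 1,2-diol cyclic sulfates and the Perkin closure of cyclobutane-1,1-dicarboxylates from malonates and 1,3-dielectrophiles; a two-carbon plus two-carbon union of this kind has not been shown. Cb and Cc (both R, arms trans) are fixed by the two inversions at the (S,S)-sulfate, while Cd should form trans to the Cc arm because that rotamer closes with the least eclipsing, and being enolisable it is corrected in step 3 in any case. The selectivity needed is 4-exo over 3-exo closure: with a plain succinate the surviving enolate can move by proton transfer to the carbon already alkylated and close a cyclopropane much faster, whereas here the charge rests on the malonate carbon, some ten pKa units below Cd–H, so that no carbanion next to Cc exists as long as LiN(iPr)2 stays below two equivalents per 4. The weakly basic malonate also holds back E2 loss of sulfate and tolerates heating that a lithium ester enolate would not, and the three substituted chain carbons favour the folded rotamer needed for closure.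

Step 3
Reactants: 7 triethyl (2S,3R,4R)-3,4-bis(benzyloxymethyl)cyclobutane-1,1,2-tricarboxylate
Product: 9 diethyl (1S,2S,3R,4R)-3,4-bis(benzyloxymethyl)cyclobutane-1,2-dicarboxylate (all-trans), via C1-epimer mixture 8 (not isolated)
Conditions: LiCl, H2O, DMSO, 160 °C; then NaOEt (cat.), EtOH, 50 °C
Reagents that add atoms: none
Why: Krapcho dealkoxycarbonylation removes one geminal ester, and ethoxide equilibration of the enolisable centres Ca and Cd should then funnel all epimers into the isomer with every substituent trans to both neighbours, the fixed Cb and Cc centres deciding the absolute sense.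

Step 4
Reactants: 9 diethyl (1S,2S,3R,4R)-3,4-bis(benzyloxymethyl)cyclobutane-1,2-dicarboxylate
Product: 10 diethyl (1S,2S,3R,4R)-3,4-bis(hydroxymethyl)cyclobutane-1,2-dicarboxylate
Conditions: H2 (1 atm), Pd/C, EtOH, rt
Reagents that add atoms: none
Why: Neutral hydrogenolysis of benzyl ethers leaves esters and stereocentres alone, and the trans-1,2 relation of each CH2OH to its neighbouring ester should prevent lactonisation.

Step 5
Reactants: 10 diethyl (1S,2S,3R,4R)-3,4-bis(hydroxymethyl)cyclobutane-1,2-dicarboxylate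
Product: 12 diethyl (1S,2S,3R,4R)-3,4-bis(azidomethyl)cyclobutane-1,2-dicarboxylate, via bis-mesylate 11 (not isolated)
Conditions: MsCl, Et3N, CH2Cl2, 0 °C; then NaN3, DMF, 70 °C
Reagents that add atoms: sodium azide [Na+].[N-]=[N+]=[N-]; methanesulfonyl chloride CS(=O)(=O)Cl (its atoms stay only in 11)
Why: Sulfonate activation and SN2 displacement by azide take place at primary carbons only, so no stereocentre is involved.

Step 6
Reactants: 12 diethyl (1S,2S,3R,4R)-3,4-bis(azidomethyl)cyclobutane-1,2-dicarboxylate
Product: 13 diethyl (1S,2S,3R,4R)-3,4-bis(aminomethyl)cyclobutane-1,2-dicarboxylate dihydrochloride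
Conditions: H2 (1 atm), Pd/C, HCl (2 equiv), EtOH, rt
Reagents that add atoms: hydrogen chloride Cl
Why: Catalytic hydrogenation of alkyl azides is clean, and trapping the amines as ammonium salts should keep them from attacking the cis-1,3 ethyl esters.

Step 7
Reactants: 13 diethyl (1S,2S,3R,4R)-3,4-bis(aminomethyl)cyclobutane-1,2-dicarboxylate dihydrochloride; 14 2-(trichloroacetyl)pyrrole
Product: 15 diethyl (1S,2S,3R,4R)-3,4-bis[(1H-pyrrole-2-carboxamido)methyl]cyclobutane-1,2-dicarboxylate
Conditions: 14 (2.2 equiv), Na2CO3, DMF, rt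
Reagents that add atoms: none
Why: Haloform-type acyl transfer from a trichloromethyl ketone to a primary amine is the standard way to make pyrrole-2-carboxamides and needs neither a coupling agent nor pyrrole N-protection.

Step 8
Reactants: 15 diethyl (1S,2S,3R,4R)-3,4-bis[(1H-pyrrole-2-carboxamido)methyl]cyclobutane-1,2-dicarboxylate
Product: 16 (1S,2S,3R,4R)-3,4-bis[(1H-pyrrole-2-carboxamido)methyl]cyclobutane-1,2-dicarboxylic acid
Conditions: LiOH, THF–H2O, rt; then aq. HCl to pH 3
Reagents that add atoms: lithium hydroxide [Li+].[OH-]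
Why: Saponification cleaves the ethyl esters much faster than the secondary amides, and any enolisation at Ca or Cd is harmless because the all-trans array is already the most stable one.

Step 9
Reactants: 16 (1S,2S,3R,4R)-3,4-bis[(1H-pyrrole-2-carboxamido)methyl]cyclobutane-1,2-dicarboxylic acid
Product: 19 N,N'-{[(1R,2R,3S,4S)-3,4-bis(chloroacetyl)cyclobutane-1,2-diyl]bis(methylene)}bis(1H-pyrrole-2-carboxamide), via bis(mixed anhydride) 17 (not isolated), via bis(diazoketone) 18 (not isolated)
Conditions: i-BuOCOCl, N-methylmorpholine, THF–DMF, −20 °C; CH2N2, Et2O, 0 °C; then HCl (4 M in dioxane), 0 °C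
Reagents that add atoms: diazomethane C=[N+]=[N-]; hydrogen chloride Cl; isobutyl chloroformate CC(C)COC(=O)Cl (its atoms stay only in 17)
Why: Acylation of diazomethane by a mixed carbonic anhydride (the first half of the Arndt–Eistert sequence, routine beside amide N–H in peptide chemistry) followed by hydrochlorination of the diazoketone gives chloromethyl ketones under conditions that do not disturb Ca and Cd.

Step 10
Reactants: 19 N,N'-{[(1R,2R,3S,4S)-3,4-bis(chloroacetyl)cyclobutane-1,2-diyl]bis(methylene)}bis(1H-pyrrole-2-carboxamide)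
Product: 21 N,N'-{[(1R,2R,3S,4S)-3,4-bis(aminoacetyl)cyclobutane-1,2-diyl]bis(methylene)}bis(1H-pyrrole-2-carboxamide) dihydrochloride, via bis(diformylimide) 20 (not isolated)
Conditions: NaN(CHO)2, MeCN, 35 °C; then HCl, MeOH, rt
Reagents that add atoms: sodium diformylamide [Na+].O=C[N-]C=O; hydrogen chloride Cl
Why: This Gabriel-type amination uses a weakly basic nitrogen nucleophile that substitutes α-chloro ketones without Favorskii or epimerisation problems, and acidic methanolysis frees the amines directly as stable salts.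

Step 11
Reactants: 21 N,N'-{[(1R,2R,3S,4S)-3,4-bis(aminoacetyl)cyclobutane-1,2-diyl]bis(methylene)}bis(1H-pyrrole-2-carboxamide) dihydrochloride
Product: 23 N,N'-{[(1R,2R,3S,4S)-3,4-bis(2-amino-1H-imidazol-5-yl)cyclobutane-1,2-diyl]bis(methylene)}bis(1H-pyrrole-2-carboxamide) (target), via bis-hydrochloride 22 (not isolated)
Conditions: NH2CN, H2O, pH 4.5, 95 °C; then NaOH (2 equiv), C18 desalting
Reagents that add atoms: cyanamide N#CN
Why: Condensation of an α-amino ketone with cyanamide (Marckwald-type imidazole synthesis) guanylates the amine and cyclodehydrates onto the ketone, turning Ca and Cd into non-enolisable imidazolyl-bearing centres with their configuration kept.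

Compound list
1 | (2S,3S)-1,4-di-O-benzylthreitol | O[C@@H](COCc1ccccc1)[C@@H](O)COCc1ccccc1 | starting material
2 | (4S,5S)-4,5-bis(benzyloxymethyl)-1,3,2-dioxathiolane 2-oxide | O=S1O[C@@H](COCc2ccccc2)[C@H](COCc2ccccc2)O1 | intermediate
3 | (4S,5S)-4,5-bis(benzyloxymethyl)-1,3,2-dioxathiolane 2,2-dioxide | O=S1(=O)O[C@@H](COCc2ccccc2)[C@H](COCc2ccccc2)O1 | intermediate
4 | triethyl ethane-1,1,2-tricarboxylate | CCOC(=O)CC(C(=O)OCC)C(=O)OCC | starting material
5 | dilithium bis-enolate of 4 | [Li+].[Li+].CCOC([O-])=CC(C(=O)OCC)=C([O-])OCC | intermediate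
6 | dilithium salt of the ring-opened adduct (Cd–Cc bond formed with inversion, malonate enolate at Ca, Cb still bearing OSO3 in its original spatial arrangement) | [Li+].[Li+].[O-]S(=O)(=O)O[C@@H](COCc1ccccc1)[C@@H](COCc1ccccc1)[C@H](C(=O)OCC)C(C(=O)OCC)=C([O-])OCC | intermediate
7 | triethyl (2S,3R,4R)-3,4-bis(benzyloxymethyl)cyclobutane-1,1,2-tricarboxylate | CCOC(=O)C1(C(=O)OCC)[C@H](COCc2ccccc2)[C@@H](COCc2ccccc2)[C@@H]1C(=O)OCC | intermediate
8 | diethyl 3,4-bis(benzyloxymethyl)cyclobutane-1,2-dicarboxylate, mixture of C1 epimers | CCOC(=O)C1[C@H](COCc2ccccc2)[C@@H](COCc2ccccc2)[C@@H]1C(=O)OCC | intermediate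
9 | diethyl (1S,2S,3R,4R)-3,4-bis(benzyloxymethyl)cyclobutane-1,2-dicarboxylate | CCOC(=O)[C@H]1[C@H](COCc2ccccc2)[C@@H](COCc2ccccc2)[C@@H]1C(=O)OCC | intermediate
10 | diethyl (1S,2S,3R,4R)-3,4-bis(hydroxymethyl)cyclobutane-1,2-dicarboxylate | CCOC(=O)[C@H]1[C@H](CO)[C@@H](CO)[C@@H]1C(=O)OCC | intermediate
11 | diethyl (1S,2S,3R,4R)-3,4-bis(mesyloxymethyl)cyclobutane-1,2-dicarboxylate | CCOC(=O)[C@H]1[C@H](COS(C)(=O)=O)[C@@H](COS(C)(=O)=O)[C@@H]1C(=O)OCC | intermediate
12 | diethyl (1S,2S,3R,4R)-3,4-bis(azidomethyl)cyclobutane-1,2-dicarboxylate | CCOC(=O)[C@H]1[C@H](CN=[N+]=[N-])[C@@H](CN=[N+]=[N-])[C@@H]1C(=O)OCC | intermediate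
13 | diethyl (1S,2S,3R,4R)-3,4-bis(aminomethyl)cyclobutane-1,2-dicarboxylate dihydrochloride | Cl.Cl.CCOC(=O)[C@H]1[C@H](CN)[C@@H](CN)[C@@H]1C(=O)OCC | intermediate
14 | 2-(trichloroacetyl)pyrrole | O=C(c1ccc[nH]1)C(Cl)(Cl)Cl | starting material
15 | diethyl (1S,2S,3R,4R)-3,4-bis[(1H-pyrrole-2-carboxamido)methyl]cyclobutane-1,2-dicarboxylate | CCOC(=O)[C@H]1[C@H](CNC(=O)c2ccc[nH]2)[C@@H](CNC(=O)c2ccc[nH]2)[C@@H]1C(=O)OCC | intermediate
16 | (1S,2S,3R,4R)-3,4-bis[(1H-pyrrole-2-carboxamido)methyl]cyclobutane-1,2-dicarboxylic acid | OC(=O)[C@H]1[C@H](CNC(=O)c2ccc[nH]2)[C@@H](CNC(=O)c2ccc[nH]2)[C@@H]1C(=O)O | intermediate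
17 | bis(isobutyl carbonic) anhydride of 16 | CC(C)COC(=O)OC(=O)[C@H]1[C@H](CNC(=O)c2ccc[nH]2)[C@@H](CNC(=O)c2ccc[nH]2)[C@@H]1C(=O)OC(=O)OCC(C)C | intermediate
18 | all-trans bis(diazoacetyl)cyclobutane bis(pyrrole amide) | [N-]=[N+]=CC(=O)[C@H]1[C@H](CNC(=O)c2ccc[nH]2)[C@@H](CNC(=O)c2ccc[nH]2)[C@@H]1C(=O)C=[N+]=[N-] | intermediate
19 | N,N'-{[(1R,2R,3S,4S)-3,4-bis(chloroacetyl)cyclobutane-1,2-diyl]bis(methylene)}bis(1H-pyrrole-2-carboxamide) | ClCC(=O)[C@H]1[C@H](CNC(=O)c2ccc[nH]2)[C@@H](CNC(=O)c2ccc[nH]2)[C@@H]1C(=O)CCl | intermediate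
20 | all-trans bis[(diformylamino)acetyl]cyclobutane bis(pyrrole amide) | O=CN(C=O)CC(=O)[C@H]1[C@H](CNC(=O)c2ccc[nH]2)[C@@H](CNC(=O)c2ccc[nH]2)[C@@H]1C(=O)CN(C=O)C=O | intermediate
21 | N,N'-{[(1R,2R,3S,4S)-3,4-bis(aminoacetyl)cyclobutane-1,2-diyl]bis(methylene)}bis(1H-pyrrole-2-carboxamide) dihydrochloride | Cl.Cl.NCC(=O)[C@H]1[C@H](CNC(=O)c2ccc[nH]2)[C@@H](CNC(=O)c2ccc[nH]2)[C@@H]1C(=O)CN | intermediate
22 | dihydrochloride of 23 | Cl.Cl.Nc1ncc([C@H]2[C@H](CNC(=O)c3ccc[nH]3)[C@@H](CNC(=O)c3ccc[nH]3)[C@@H]2c2cnc(N)[nH]2)[nH]1 | intermediate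
23 | N,N'-{[(1R,2R,3S,4S)-3,4-bis(2-amino-1H-imidazol-5-yl)cyclobutane-1,2-diyl]bis(methylene)}bis(1H-pyrrole-2-carboxamide) | Nc1ncc([C@H]2[C@H](CNC(=O)c3ccc[nH]3)[C@@H](CNC(=O)c3ccc[nH]3)[C@@H]2c2cnc(N)[nH]2)[nH]1 | target

Total step count: 11. Longest linear sequence: 11 steps (1 → 23).

Steps most likely to fail

Step 2. The strongly basic dianion may eliminate 3 instead of substituting it. The 4-exo displacement of the secondary sulfate monoester may also be so slow that 6 is lost through elimination, lactonisation by the Cd ester carbonyl or O-alkylation of the malonate. The fallback builds the ring by known chemistry of a different kind, a [2+2] photocycloaddition followed by resolution. It is a fresh entry that draws on no numbered compound before 12. It sets out from commercial maleic anhydride and (E)-1,4-dichlorobut-2-ene and comes back to the route at 12.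
- Acetophenone-sensitised irradiation (MeCN, Pyrex-filtered medium-pressure Hg lamp) should give racemic cis-fused 6,7-trans-bis(chloromethyl)-3-oxabicyclo[3.2.0]heptane-2,4-dione F1, the alkene geometry being kept.
- EtOH with H2SO4 at reflux converts it into the racemic cis-1,2-diester F2.
- NaOEt in EtOH epimerises the more crowded ester carbon to the racemic all-trans diethyl 3,4-bis(chloromethyl)cyclobutane-1,2-dicarboxylate F3.
- NaN3 and NaI in DMF give the racemic bis-azide F4.
- Preparative chromatography on a chiral stationary phase separates the (1S,2S,3R,4R)-enantiomer, which is 12.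

Step 9. Three things may go wrong here.
- Double activation of the poorly soluble diacid may remain incomplete.
- The mixed anhydride may be captured by an arm amide or a pyrrole nitrogen.
- Unactivated acid may be methylated by CH2N2.

The fallback avoids diazo chemistry. It sets out from diester 15, so step 8 is skipped, and comes back at 19. Acyl substitution with excess dimethylsulfoxonium methylide (Me3S(O)I, KOt-Bu, THF, reflux, enough to cover the four N–H) should give the bis(β-keto sulfoxonium ylide) F5. Protonation and chloride attack (LiCl, MeSO3H, THF, 65 °C) expel dimethyl sulfoxide and deliver 19.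

Step 11. The free α-amino ketone may self-condense to dihydropyrazines, only one of the two ketones may annulate, and cyanamide may hydrolyse at 95 °C. The fallback forms the imidazoles from the halo ketone with an intact guanidine. It sets out from 19, so step 10 is skipped, and comes back at 23. N-Boc-guanidine (excess) with NaI in DMF at rt should give the bis(2-amino-1-Boc-imidazol-4-yl)cyclobutane F6. TFA in CH2Cl2 followed by neutralisation gives 23.

Further compounds
F1 | step 2 | rac-6,7-trans-bis(chloromethyl)-3-oxabicyclo[3.2.0]heptane-2,4-dione (cis ring fusion; one enantiomer drawn) | O=C1OC(=O)[C@H]2[C@H](CCl)[C@@H](CCl)[C@H]21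
F2 | step 2 | rac-diethyl 3,4-trans-bis(chloromethyl)cyclobutane-1,2-cis-dicarboxylate (one enantiomer drawn) | CCOC(=O)[C@H]1[C@H](CCl)[C@@H](CCl)[C@H]1C(=O)OCC
F3 | step 2 | rac-diethyl all-trans-3,4-bis(chloromethyl)cyclobutane-1,2-dicarboxylate (one enantiomer drawn) | CCOC(=O)[C@H]1[C@H](CCl)[C@@H](CCl)[C@@H]1C(=O)OCC
F4 | step 2 | rac-diethyl all-trans-3,4-bis(azidomethyl)cyclobutane-1,2-dicarboxylate (racemate of 12; one enantiomer drawn) | CCOC(=O)[C@H]1[C@H](CN=[N+]=[N-])[C@@H](CN=[N+]=[N-])[C@@H]1C(=O)OCC
F5 | step 9 | all-trans bis[(dimethylsulfoxonio)methanidylcarbonyl]cyclobutane bis(pyrrole amide) | C[S+](C)(=O)[CH-]C(=O)[C@H]1[C@H](CNC(=O)c2ccc[nH]2)[C@@H](CNC(=O)c2ccc[nH]2)[C@@H]1C(=O)[CH-][S+](C)(C)=O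
F6 | step 11 | di-tert-butyl 4,4'-{(1S,2S,3R,4R)-3,4-bis[(1H-pyrrole-2-carboxamido)methyl]cyclobutane-1,2-diyl}bis(2-amino-1H-imidazole-1-carboxylate) | CC(C)(C)OC(=O)n1cc(nc1N)[C@H]1[C@H](CNC(=O)c2ccc[nH]2)[C@@H](CNC(=O)c2ccc[nH]2)[C@@H]1c1cn(C(=O)OC(C)(C)C)c(N)n1
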